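The flavone is disconnected at the C4–C4a aryl ketone bond of ring A. C4a lies between the O1-bearing C8a and the methoxylated C5, and ring B has methoxyls on both C2' and C6', so an acylium ion generated from a β-aryloxycinnamic acid has only ring A to attack. A bromine placed at the future C8 closes off the competing ortho carbon. A single acid-mediated Friedel–Crafts cycloacylation therefore forms C4–C4a and the pyranone ring C. The precursor is (Z)-3-(2-bromo-4,5-dimethoxyphenoxy)-3-(2,3,5,6-tetramethoxyphenyl)prop-2-enoic acid, assembled by oxa-Michael addition of the bromophenol to an aryl ynoate; the bromine is removed at the end.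

Key step: step 6

Assumption: the oxa-Michael addition of step 4 is drawn as giving the Z enoate (anti addition); any E isomer is carried forward, since the enol ether geometry should equilibrate in the acid of step 6.

Step 1
Reactants: 1 3,4-dimethoxyphenol
Product: 2 2-bromo-4,5-dimethoxyphenol
Conditions: NBS (1.0 equiv), MeCN, −10 → 0 °C, dark
Reagents that add atoms: N-bromosuccinimide, O=C1CCC(=O)N1Br
Why: Electrophilic aromatic bromination of a phenol with NBS is expected ortho to the hydroxyl at C6, which is also para to the C3 methoxyl and unhindered, and not at C2, which is wedged between two oxygen substituents; one equivalent at low temperature limits dibromination and quinone formation.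

Step 2
Reactants: 3 1,2,4,5-tetramethoxybenzene
Product: 5 3-iodo-1,2,4,5-tetramethoxybenzene, via (2,3,5,6-tetramethoxyphenyl)lithium 4 (not isolated)
Conditions: n-BuLi (1.05 equiv), TMEDA, THF, 0 °C → rt; then I2, THF, −78 °C → rt
Reagents that add atoms: n-butyllithium, [Li]CCCC (lithium of 4 only); iodine, II
Why: Directed ortho-metalation followed by iodinolysis: either of the two equivalent ring hydrogens sits between two methoxyls and is removed by n-BuLi/TMEDA, and quenching the aryllithium with I2 avoids the oxidation to a quinone that electrophilic iodination of so electron-rich an arene would invite.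

Step 3
Reactants: 5 3-iodo-1,2,4,5-tetramethoxybenzene; 6 ethyl propiolate
Product: 7 ethyl 3-(2,3,5,6-tetramethoxyphenyl)prop-2-ynoate
Conditions: PdCl2(PPh3)2 (3 mol%), CuI (6 mol%), K2CO3 (2 equiv), THF, 65 °C, 6 (3 equiv) added slowly
Reagents that add atoms: none
Why: Sonogashira coupling of an aryl iodide with a terminal ynoate, run with a heterogeneous carbonate base and slow alkyne addition because amine bases add to and oligomerise ethyl propiolate; the iodide is chosen so that oxidative addition to zerovalent palladium stays feasible despite the two ortho methoxyls.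

Step 4
Reactants: 2 2-bromo-4,5-dimethoxyphenol; 7 ethyl 3-(2,3,5,6-tetramethoxyphenyl)prop-2-ynoate
Product: 8 ethyl (Z)-3-(2-bromo-4,5-dimethoxyphenoxy)-3-(2,3,5,6-tetramethoxyphenyl)prop-2-enoate
Conditions: Cs2CO3 (0.3 equiv), DMF, 80 °C
Reagents that add atoms: none
Why: Base-catalysed oxa-Michael addition of the phenoxide of 2 to the β-carbon of the ynoate, the vinyl anion being protonated by further phenol so that the base turns over; anti addition should place the ester cis to the aryloxy group (Z), and no stereocentre is formed.

Step 5
Reactants: 8 ethyl (Z)-3-(2-bromo-4,5-dimethoxyphenoxy)-3-(2,3,5,6-tetramethoxyphenyl)prop-2-enoate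
Product: 9 (Z)-3-(2-bromo-4,5-dimethoxyphenoxy)-3-(2,3,5,6-tetramethoxyphenyl)prop-2-enoic acid
Conditions: LiOH·H2O (3 equiv), THF–EtOH–H2O, 40 °C; then 1 M HCl to pH 3, 0 °C
Reagents that add atoms: lithium hydroxide, [Li+].[OH-] (its oxygen ends up in the carboxyl group)
Why: Ester saponification by hydroxide at the acyl carbon; the enol ether, the aryl bromide and the methyl ethers are inert to LiOH at 40 °C, and cold, careful acidification frees the acid without hydrolysing the acid-sensitive enol ether.

Step 6
Reactants: 9 (Z)-3-(2-bromo-4,5-dimethoxyphenoxy)-3-(2,3,5,6-tetramethoxyphenyl)prop-2-enoic acid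
Product: 11 8-bromo-5,6-dimethoxy-2-(2,3,5,6-tetramethoxyphenyl)-4H-chromen-4-one, via acylium ion 10 (not isolated)
Conditions: Eaton's reagent (P2O5 in MeSO3H, 1:10 w/w), 0.03 M, rt → 40 °C; ice/NaHCO3 quench
Reagents that add atoms: none
Why: P2O5/MeSO3H dehydrates the carboxylic acid to the acylium ion 10, whose carbon (future C4) attacks the one unsubstituted ortho carbon of the aryloxy ring (future C4a), and loss of that ring proton rearomatises ring A and completes the pyranone. The closest known reaction type is the Ruhemann-type cycloacylation of β-aryloxycinnamic acids to flavones, an intramolecular Friedel–Crafts acylation of an aryl vinyl ether. Ring C closes as a six-membered Friedel–Crafts ring in which the acyl carbon bonds to an arene carbon whose C4a–C8a π bond ends up inside the new ring, the cis relation of carboxyl and aryloxy group across C2=C3 keeping the two termini within reach. No stereocentre is created. The step needs regioselectivity between the two ortho carbons of the aryloxy ring and chemoselectivity against ring B: the bromine occupies the less crowded ortho carbon (future C8) that would otherwise react first, so bonding must occur at the carbon flanked by the ether oxygen and the C5 methoxyl, both of which activate it, while ring B has methoxyls on both C2' and C6' and so offers no ortho carbon for an indenone closure. Any E acid should converge on the same product, because protonation of the carbonyl in the strong acid lowers the C2=C3 bond order and lets the geometry equilibrate, and dilution at near-ambient temperature is meant to spare the nucleophilic C4' carbon of ring B and the C–Br bond.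

Step 7
Reactants: 11 8-bromo-5,6-dimethoxy-2-(2,3,5,6-tetramethoxyphenyl)-4H-chromen-4-one
Product: 12 5,6,2',3',5',6'-hexamethoxyflavone [5,6-dimethoxy-2-(2,3,5,6-tetramethoxyphenyl)-4H-chromen-4-one]
Conditions: Pd(OAc)2 (5 mol%), PPh3 (20 mol%), HCO2H, Et3N, DMF, 80 °C
Reagents that add atoms: none
Why: Palladium-catalysed hydrodehalogenation with formate as the hydride donor: zerovalent palladium inserts into the C8–Br bond, formate exchanges for bromide and loses CO2, and reductive elimination gives the C8–H flavone, a homogeneous system that should leave the C2=C3 bond, the carbonyl and the six methoxyls untouched.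

Compound list
1 | 3,4-dimethoxyphenol | COc1ccc(O)cc1OC | starting material
2 | 2-bromo-4,5-dimethoxyphenol | COc1cc(O)c(Br)cc1OC | intermediate
3 | 1,2,4,5-tetramethoxybenzene | COc1cc(OC)c(OC)cc1OC | starting material
4 | (2,3,5,6-tetramethoxyphenyl)lithium | [Li]c1c(OC)c(OC)cc(OC)c1OC | intermediate (not isolated)
5 | 3-iodo-1,2,4,5-tetramethoxybenzene | COc1cc(OC)c(OC)c(I)c1OC | intermediate
6 | ethyl propiolate (ethyl prop-2-ynoate) | C#CC(=O)OCC | starting material
7 | ethyl 3-(2,3,5,6-tetramethoxyphenyl)prop-2-ynoate | CCOC(=O)C#Cc1c(OC)c(OC)cc(OC)c1OC | intermediate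
8 | ethyl (Z)-3-(2-bromo-4,5-dimethoxyphenoxy)-3-(2,3,5,6-tetramethoxyphenyl)prop-2-enoate | CCOC(=O)/C=C(\Oc1cc(OC)c(OC)cc1Br)c1c(OC)c(OC)cc(OC)c1OC | intermediate
9 | (Z)-3-(2-bromo-4,5-dimethoxyphenoxy)-3-(2,3,5,6-tetramethoxyphenyl)prop-2-enoic acid | OC(=O)/C=C(\Oc1cc(OC)c(OC)cc1Br)c1c(OC)c(OC)cc(OC)c1OC | intermediate
10 | (Z)-3-(2-bromo-4,5-dimethoxyphenoxy)-3-(2,3,5,6-tetramethoxyphenyl)prop-2-enoylium (acylium ion) | O=[C+]/C=C(\Oc1cc(OC)c(OC)cc1Br)c1c(OC)c(OC)cc(OC)c1OC | intermediate (not isolated)
11 | 8-bromo-5,6-dimethoxy-2-(2,3,5,6-tetramethoxyphenyl)-4H-chromen-4-one | COc1cc(Br)c2oc(-c3c(OC)c(OC)cc(OC)c3OC)cc(=O)c2c1OC | intermediate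
12 | 5,6,2',3',5',6'-hexamethoxyflavone | COc1cc(OC)c(OC)c(-c2cc(=O)c3c(OC)c(OC)ccc3o2)c1OC | target

Total step count: 7.
Longest linear sequence: 6 steps (3 → 5 → 7 → 8 → 9 → 11 → 12, steps 2 to 7).

Steps most likely to fail

Step 6 (key step). Several processes could divert the acylium ion:
- intermolecular acylation or methanesulfonylation at the electron-rich C4' carbon of ring B;
- ipso attack at the brominated carbon with loss or migration of bromine, which would erode the regiocontrol;
- O-acylation by a ring-B ortho methoxyl of the E acid with loss of methyl (lactonisation);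
- hydrolytic cleavage of the enol ether by adventitious water.

Fallback: a classical chalcone route that sets out from 1 and from the aryllithium 4 and rejoins the route at 12. Compound 1 is protected with MOMCl/i-Pr2NEt in CH2Cl2 as 1,2-dimethoxy-4-(methoxymethoxy)benzene F1. n-BuLi in THF at 0 °C should remove the hydrogen between the two oxygen substituents to give [2,3-dimethoxy-6-(methoxymethoxy)phenyl]lithium F2, which is acetylated with N-methoxy-N-methylacetamide to 1-[2,3-dimethoxy-6-(methoxymethoxy)phenyl]ethanone F3. HCl in MeOH then frees 1-(6-hydroxy-2,3-dimethoxyphenyl)ethanone F4. Separately, 4 is quenched with DMF to give 2,3,5,6-tetramethoxybenzaldehyde F5. Claisen–Schmidt condensation of F4 with F5 (KOH, EtOH) should give (E)-1-(6-hydroxy-2,3-dimethoxyphenyl)-3-(2,3,5,6-tetramethoxyphenyl)prop-2-en-1-one F6. I2 (catalytic) in DMSO at 120 °C cyclises and dehydrogenates F6 to 12, so neither the bromine nor step 7 is needed.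

Step 4. The conjugate addition may be sluggish, because the β-carbon is electronically deactivated by the electron-rich aryl group and screened by its two ortho methoxyls. Transesterification or ester cleavage by the phenoxide and base-induced decomposition of the ynoate could then outrun C–O bond formation.

Fallback: sets out from 7 and 2 and comes back at 8. Hydroiodination of 7 with NaI in AcOH at 80 °C should give ethyl (Z)-3-iodo-3-(2,3,5,6-tetramethoxyphenyl)prop-2-enoate F7. An Ullmann-type O-vinylation of 2 with F7 (CuI, N,N-dimethylglycine, Cs2CO3, dioxane, 90 °C) then forms the C–O bond at copper and not by Michael attack, with retention of geometry, giving 8. The activated vinyl iodide should react well ahead of the electron-rich aryl bromide.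

Step 3. The propiolate may be consumed by base-induced oligomerisation and copper-mediated oxidative dimerisation faster than the cross-coupling, which is slowed by the two methoxyls flanking the C–I bond.

Fallback: sets out from 5 and comes back at 7; the ester carbon is introduced by acylating an acetylide instead of coupling the intact propiolate. Sonogashira coupling of 5 with the robust ethynyltrimethylsilane (PdCl2(PPh3)2, CuI, Et3N, DMF, 70 °C) should give trimethyl[(2,3,5,6-tetramethoxyphenyl)ethynyl]silane F8. K2CO3 in MeOH removes the silyl group to give 3-ethynyl-1,2,4,5-tetramethoxybenzene F9. n-BuLi (1.0 equiv, THF, −78 °C) forms lithium (2,3,5,6-tetramethoxyphenyl)ethynide F10, which is quenched with ethyl chloroformate to give 7.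

Further compounds
F1 | step 6 | 1,2-dimethoxy-4-(methoxymethoxy)benzene | COCOc1ccc(OC)c(OC)c1
F2 | step 6 | [2,3-dimethoxy-6-(methoxymethoxy)phenyl]lithium | [Li]c1c(OCOC)ccc(OC)c1OC
F3 | step 6 | 1-[2,3-dimethoxy-6-(methoxymethoxy)phenyl]ethanone | CC(=O)c1c(OCOC)ccc(OC)c1OC
F4 | step 6 | 1-(6-hydroxy-2,3-dimethoxyphenyl)ethanone | CC(=O)c1c(O)ccc(OC)c1OC
F5 | step 6 | 2,3,5,6-tetramethoxybenzaldehyde | COc1cc(OC)c(OC)c(C=O)c1OC
F6 | step 6 | (E)-1-(6-hydroxy-2,3-dimethoxyphenyl)-3-(2,3,5,6-tetramethoxyphenyl)prop-2-en-1-one | COc1cc(OC)c(OC)c(/C=C/C(=O)c2c(O)ccc(OC)c2OC)c1OC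
F7 | step 4 | ethyl (Z)-3-iodo-3-(2,3,5,6-tetramethoxyphenyl)prop-2-enoate | CCOC(=O)/C=C(\I)c1c(OC)c(OC)cc(OC)c1OC
F8 | step 3 | trimethyl[(2,3,5,6-tetramethoxyphenyl)ethynyl]silane | COc1cc(OC)c(OC)c(C#C[Si](C)(C)C)c1OC
F9 | step 3 | 3-ethynyl-1,2,4,5-tetramethoxybenzene | COc1cc(OC)c(OC)c(C#C)c1OC
F10 | step 3 | lithium (2,3,5,6-tetramethoxyphenyl)ethynide | [Li]C#Cc1c(OC)c(OC)cc(OC)c1OC
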